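The ratio of L charged to E charged, cL/cE, the charge ratio 29.4 (the monomer-to-initiator ratio), opened the meeting on this flask.

all flasks: E 17 µM

| run | L | X | remark | time |
|---|---|---|---|---|
| oak | 0.25 mM | 0.15 mM | run made earlier |  |
| elm | 1 mM | 0.15 mM | run made earlier |  |
| larch | 0.50 mM | 0.30 mM | run made earlier |  |
| flask | 0.50 mM | 0.150 mM |  | 2.5 min |

| run | time / s | D / % | L / % |
|---|---|---|---|
| oak | 25.0 | 41 | 39 |
| oak | 50.0 | 52 | 15 |
| oak | 60.0 | 60 | 12 |
| oak | 90.0 | 66 | 5 |
| elm | 10.0 | 21 | 69 |
| elm | 15.0 | 29 | 62 |
| elm | 40.0 | 59 | 34 |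
| elm | 90.0 | 75 | 7 |
| larch | 25.0 | 34 | 33 |
| larch | 50.0 | 49 | 11 |
| larch | 60.0 | 51 | 12 |
| larch | 90.0 | 57 | 5 |

(each reading ± 1.5 percentage points)

- the average divides the monomer in chains by the number of chains, living and dead together; two radicals that join make one chain
- the earlier runs do not show the number of chains; that part of a forecast is a guess

1. average number of monomer units in a chain (living and dead chains, two that joined counted as one) at 2.5 min
2. part of the L that has reacted at 2.5 min

The first speaker held that dp equals the charge ratio times y, the share of L that ends as D, divided by s, the share of E used, provided each E used ends as one chain: its two radicals start two chains, and these join into one. She took y from the last oak and elm readings, about 70.5 %. At one end, with s equal to one, dp comes to 20.7; at the other end, with y held, dp rises as s falls. Since the runs show no chains, she committed to that floor, left s open and offered no figure for c.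

The forecaster gave dp 30, range 12 to 60, and c 98 %, range 96 % to 99.5 %, taking about 13 µM chains and noting: “The chain count is a guess”. The first speaker pointed out that her floor lay above the forecast's low end.

The flask gave dp 91.5 and c 98.6 %.

    X + L → Q (k = 99.5 M⁻¹ s⁻¹)
    2 J → Z (k = 2.00 × 10⁸ M⁻¹ s⁻¹)
    L + G → J + D (k = 7.68 × 10⁷ M⁻¹ s⁻¹)
    L + J → D + J, rate k4*[J]*[L] (k = 1.90 × 10⁶ M⁻¹ s⁻¹)
    E → 2 G (k = 0.00183 s⁻¹)

At the asked time this flask holds D at 74.8 % and has used 24.0 % of its E, so the charge ratio gives dp 91.6. The same flask read at 6.0 min holds D at 76.0 % and has used 48.3 % of its E, so the same reckoning gives 46.3, while that flask shows dp 68.5. There L stands at 0 %, the E used comes to 0.00820 mM, Z holds 0.00555 mM, and G stands at 0.00530 mM.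

Readings and results were computed for an exercise; the scatter is artificial.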